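# Synthesis plan for CNP0251577.3: an aryl cyclobutane triacid esterified three times with a cyclopenta[c]pyridinol

## The problem

The target is a triester in which three molecules of one amino alcohol, a cis-fused 2,4,7-trimethyloctahydrocyclopenta[c]pyridin-6-ol, are bound through O6 to the three carboxyl groups of an aryl cyclobutane triacid, so that 15 of the 19 stereocentres sit in three identical units and the synthesis can be convergent. The cyclobutane, numbered here C1 (quaternary, methyl and carboxyl), C2 (CH–aryl), C3 (CH–carboxyl) and C4 (CH–side chain), is fully substituted and unsymmetrical and therefore is not a cinnamate photodimer. The aryl group and the C3 carboxyl are cis, the C4 chain and the C1 carboxyl are cis, and the two pairs lie on opposite faces; only C3 can be corrected once the ring exists (and can be lost under base), whereas C1 is quaternary and C2 and C4 carry no handle, so the four centres must be set together and their absolute configuration must come from a catalyst. In the amino alcohol the ring fusion (C4a, C7a) and the C7 methyl group can be controlled from one another on a bicyclic ketone, C4 must be brought in from a chiral building block, and the ester oxygen lies on the convex face beside the C7 methyl group, which calls for esterification with inversion. The groups at risk are the C3 hydrogen, the (E)-trisubstituted enoate (isomerisation, hydrogenation), the oxidisable guaiacol ring, three basic amines and the neopentyl-type C1 carboxyl. The enabling feature is that C2 (benzylic) and C3 (α to a carboxyl) are neighbours with cis substituents, which is the 2,5-cis pattern of a 5-arylproline ester without its nitrogen. The second cis pair, a ring-bound CH2 at C4 and the carboxyl at C1, is a γ-lactone in disguise and the trace of an α-methylbutenolide dipolarophile.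

## Retrosynthesis

**Ester bonds.** Target 28 is the phenol of benzyl ether 27, and 27 is cut at the three O–C6 bonds into triacid 16 and three molecules of amino alcohol 26. The alkyl–oxygen cut is preferred to the acyl–oxygen cut because the carboxylate is then the nucleophile, so the hindered C1 acid needs no activation and C3 sees no base. The alcohol required, the 6-epimer 26, is the one that hydride reduction of a ketone should give. The forward step is a triple Mitsunobu reaction with inversion that consumes three molecules of 26 per molecule of 16. The benzyl ether is removed last with BCl3, since hydrogenolysis would endanger the enoate.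

**Side chain.** Triacid 16 comes from trimethyl ester 15. The enoate methyl group of 15 is cut back to enol phosphate 14 and β-keto ester 13, and the CH2–CH2 bond of 13 is cut into iodide 10 and methyl acetoacetate 11. This is preferred to olefination of a methyl ketone because the enol phosphate/cuprate pair fixes the (E) geometry. The precursor 10 carries only a CH2I group at C4.

**Lactone.** Iodide 10 comes from hydroxy diester 9, and 9 from lactone 7 by reconnecting the C4 CH2–O to the C1 carboxyl. Lactone 7 is a rigid bicycle that hides the C1 acid and the C4 arm in one ring. The forward opening must spare the benzyl and methyl aryl ethers, so it is done by hydrolysis, carboxylate methylation and Appel iodination, not with a silyl iodide.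

**Key disconnection.** In 7 the C2–C3 bond is cut and an NH is placed between the two carbons, which gives pyrrolidine 5 through 1,1-diazene 6. C2–C3 is the only ring bond whose two ends both stabilise a radical. A [2+2] cut at C1–C2/C3–C4 would require a crossed, face-selective union of two different alkenes. Pyrrolidine 5 is much simpler than 7, since it is one cycloaddition away from three purchasable pieces. The forward reaction must proceed with retention at both carbons and must tolerate the dialkoxyarene.

**Pyrrolidine.** Pyrrolidine 5 is cut at both C–C bonds flanking the nitrogen-bearing carbons into imine 3 and butenolide 4. Imine 3 comes from aldehyde 1 and glycine ester 2. The forward cycloaddition must be exo and enantioselective and must forge the quaternary centre next to the aryl-bearing carbon.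

**Amino alcohol.** Alcohol 26 comes from ketone 25 (reduction of ketone and carbamate), and 25 from enone 24 (hydrogenation). Enone 24 is cut at C4a–C7a, C5–C6 and C6–C7 to enyne 22 (Pauson–Khand reaction). Enyne 22 is taken back through aldehyde 21, carbamate 20 and amino alcohol 19 to bromo alcohol 17, which supplies C4, and (E)-crotylamine salt 18, whose geometry supplies C7.

## Roads not taken

Alternative 1: The cut is in the piperidine ring of the amino alcohol, at N2–C1 and C1–C7a.
- Forward step: the cyclopentenol amine A2 condenses with formaldehyde A4 to the methyleneiminium ion A3. The ring alkene attacks it at C7a, and the tertiary cation at C7 is quenched by a 1,2-hydride shift from the carbinol carbon C6, giving amino ketone A1.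
- Merits: the N-methyl group is in place from the start, no cobalt and no carbamate reduction are needed, and the tether enforces the cis ring fusion. A1 is one reduction away from 26. In step count after the cyclisation this road is better than the Pauson–Khand sequence of the chosen plan.
- Weak points: A2 already needs three defined stereocentres, including a trans 1,3-relation on a cyclopentene and an exocyclic centre. The alkene is deactivated by its allylic hydroxyl. The cation can lose a proton or be trapped by oxygen instead of accepting hydride. The hydride-shift termination on an aza-Prins cation has no close precedent.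
- Comparison: this road addresses only the thrice-used amino alcohol and leaves the cyclobutane unsolved. The chosen plan accepts a longer but precedented amino alcohol synthesis and places its key step on the cyclobutane.

Alternative 2: The cut removes C4a–C7a, C5–C6 and C6–C7 of the amino alcohol at once.
- Forward step: enyne A6 (identical with 22) gives enone A5 (identical with 24) under the cobalt carbonyl/amine N-oxide conditions of step 14.
- Merits: three C–C bonds and both rings form in one step from an acyclic precursor, the reaction class is well established, and C7/C7a follow from the alkene geometry. In bond economy and precedent it is better than the nitrogen deletion, which forms one bond.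
- Weak points: an internal alkene in a 1,7-enyne is a demanding substrate, and C7a is set only by a remote methyl group.
- Comparison: as the defining step of the whole plan it would leave the cyclobutane to conventional [2+2] chemistry, which cannot deliver an unsymmetrical ring with a quaternary carbon. The reaction is therefore kept in a supporting role (step 14). Against its higher bond count the chosen plan sets the transfer of four cyclobutane stereocentres from a one-step cycloadduct.

Alternative 3: The cut is at C4–C1 of the cyclobutane.
- Forward step: the eight-membered (Z)-allylic lactone A8 is converted into its silyl ketene acetal A9. A9 rearranges through a boat [3,3] transition state to the cyclobutane acid A7, which has cis vinyl and carboxyl groups and a silyloxymethyl group at C3.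
- Merits: the quaternary centre and a ring bond form stereospecifically. The C1 acid is obtained free, so no lactone opening and no forced hydrolysis at C1 are needed. The vinyl group could be extended to the side chain by hydroboration and cross-coupling in fewer steps than the five used here (steps 4–8). In these respects it is better than the chosen plan.
- Weak points: A8 is a medium ring with a (Z)-alkene and two contiguous stereocentres that must be made enantioselectively over many steps. The C3 substituent arrives at the alcohol oxidation level. The relation of C1 to the C2 aryl group depends on the ring conformation in the transition state.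
- Comparison: the chosen plan has to set against the easier side-chain work of A7 the fact that 7 is reached in three steps from commercial materials with all four centres controlled by one catalyst.

Key step: step 3

Remark: (E)-but-2-en-1-amine hydrochloride (18) is taken as a purchasable, geometrically pure reagent. The enantiomer of the ferrocenyl ligand in step 2 is the one that leads to 5, to be fixed by assigning the first batch.

## Route

Step 1
Reactants: 1 4-(benzyloxy)-3-methoxybenzaldehyde; 2 glycine methyl ester hydrochloride
Product: 3 methyl (E)-N-[4-(benzyloxy)-3-methoxybenzylidene]glycinate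
Conditions: Et3N, MgSO4, CH2Cl2, rt
Reagents that add atoms: none
Why: Imine condensation of an aromatic aldehyde with a primary amine, driven by the drying agent; the conjugated aldimine forms as the (E) isomer and is used crude.

Step 2
Reactants: 3 methyl (E)-N-[4-(benzyloxy)-3-methoxybenzylidene]glycinate; 4 3-methylfuran-2(5H)-one
Product: 5 methyl (3aR,4R,6R,6aS)-6-[4-(benzyloxy)-3-methoxyphenyl]-6a-methyl-1-oxohexahydro-1H-furo[3,4-c]pyrrole-4-carboxylate (aryl and ester cis; lactone on the opposite face)
Conditions: Cu(CH3CN)4PF6 (5 mol %), ClickFerrophos-type ferrocenyl diphosphine (5.5 mol %), Et3N (15 mol %), THF, −20 °C → rt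
Reagents that add atoms: none
Why: Catalytic asymmetric 1,3-dipolar cycloaddition of an N,O-chelated copper azomethine ylide: the W-shaped ylide fixes the cis relation of aryl and ester, suprafacial addition to the ring alkene fixes the cis lactone fusion, and Michael-type attack of the ester-bearing ylide carbon on the butenolide β-carbon places the methyl-bearing quaternary carbon next to the aryl-bearing one. The bulky ferrocenyl ligand on monovalent copper forces the lactone carbonyl away from the metal (exo) and selects the ylide face, which sets the absolute configuration of all four centres.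

Step 3
Reactants: 5 methyl (3aR,4R,6R,6aS)-6-[4-(benzyloxy)-3-methoxyphenyl]-6a-methyl-1-oxohexahydro-1H-furo[3,4-c]pyrrole-4-carboxylate
Product: 7 methyl (1R,5S,6R,7R)-7-[4-(benzyloxy)-3-methoxyphenyl]-1-methyl-2-oxo-3-oxabicyclo[3.2.0]heptane-6-carboxylate, via 1,1-diazene 6 (not isolated)
Conditions: PhI(OH)OTs (2.5 equiv), NH2CO2NH4 (8 equiv), CF3CH2OH, 80 °C
Reagents that add atoms: none
Why: Ammonia from the carbamate and PhI(OH)OTs give an electrophilic iodonitrene that aminates the ring nitrogen of 5 and, with loss of iodobenzene, leaves 1,1-diazene 6; 6 expels N2 to a singlet 1,4-biradical with its ends at the benzylic carbon and at the carbon α to the ester, and these recombine to the new C2–C3 bond. The closest known reaction type is the iodonitrene-mediated nitrogen deletion of NH-pyrrolidines to cyclobutanes, the one-flask form of N2 loss from 1,1-diazenes of N-aminopyrrolidines. The four-membered ring closes by radical–radical coupling of the 1,4-biradical, not by a polar exo or endo cyclisation, which turns the 3-oxa-7-azabicyclo[3.3.0]octane of 5 into the 3-oxabicyclo[3.2.0]heptane of 7. No stereocentre is created: C2 and C3 keep the cis aryl/ester geometry of the pyrrolidine because the singlet pair should collapse faster than either radical centre rotates, and C1 and C4 are untouched and locked by the lactone. The selectivity needed is recombination over β-scission of the C1–C4 bond and over rotation; both radical centres are stabilised, so N2 loss is easy, and the cis-fused lactone holds the two carbons of the new bond gauche and close. The benzyl ether keeps the phenol away from the trivalent iodine oxidant, and the excess of ammonium carbamate should make nitrogen transfer outrun attack on the dialkoxyarene.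

Step 4
Reactants: 7 methyl (1R,5S,6R,7R)-7-[4-(benzyloxy)-3-methoxyphenyl]-1-methyl-2-oxo-3-oxabicyclo[3.2.0]heptane-6-carboxylate
Product: 9 dimethyl (1R,2R,3R,4S)-2-[4-(benzyloxy)-3-methoxyphenyl]-4-(hydroxymethyl)-1-methylcyclobutane-1,3-dicarboxylate, via dipotassium hydroxy dicarboxylate 8 (not isolated)
Conditions: KOH (2.5 equiv), THF/H2O, rt; CO2 to pH 8–9, evaporate; MeI, DMF, 0 °C → rt
Reagents that add atoms: potassium hydroxide, [K+].[OH-]; iodomethane, CI
Why: Saponification opens the lactone and also cleaves the C3 methyl ester; SN2 O-methylation of the two carboxylates with MeI then gives the diester while the neutral primary hydroxyl is not alkylated (excess hydroxide is removed as hydrogen carbonate first). C3 is a carboxylate throughout and should not epimerise; the product is used at once because a γ-hydroxy ester can relactonise.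

Step 5
Reactants: 9 dimethyl (1R,2R,3R,4S)-2-[4-(benzyloxy)-3-methoxyphenyl]-4-(hydroxymethyl)-1-methylcyclobutane-1,3-dicarboxylate
Product: 10 dimethyl (1R,2R,3R,4S)-2-[4-(benzyloxy)-3-methoxyphenyl]-4-(iodomethyl)-1-methylcyclobutane-1,3-dicarboxylate
Conditions: PPh3, imidazole, I2, CH2Cl2, 0 °C
Reagents that add atoms: iodine, II
Why: Appel-type iodination: the alkoxyphosphonium ion of the primary alcohol is displaced by iodide (SN2) under cold, nearly neutral conditions that leave the ethers, the esters and the ring centres untouched.

Step 6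
Reactants: 10 dimethyl (1R,2R,3R,4S)-2-[4-(benzyloxy)-3-methoxyphenyl]-4-(iodomethyl)-1-methylcyclobutane-1,3-dicarboxylate; 11 methyl acetoacetate
Product: 13 dimethyl (1S,2R,3S,4S)-2-[4-(benzyloxy)-3-methoxyphenyl]-4-(5-methoxy-3,5-dioxopentyl)-1-methylcyclobutane-1,3-dicarboxylate, via methyl acetoacetate dianion 12 (not isolated)
Conditions: 11, NaH, THF, 0 °C; n-BuLi, 0 °C; then 10, THF/DMPU, 0 °C → rt; aq NH4Cl
Reagents that add atoms: none
Why: γ-Alkylation of a β-keto ester dianion: the terminal carbanion of 12 is its most nucleophilic site and displaces the primary iodide (SN2), forming the CH2–CH2 bond of the side chain; a primary iodide should react faster than the hindered ring esters are attacked or C3 is deprotonated.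

Step 7
Reactants: 13 dimethyl (1S,2R,3S,4S)-2-[4-(benzyloxy)-3-methoxyphenyl]-4-(5-methoxy-3,5-dioxopentyl)-1-methylcyclobutane-1,3-dicarboxylate
Product: 14 dimethyl (1S,2R,3S,4S)-2-[4-(benzyloxy)-3-methoxyphenyl]-4-[(Z)-3-(diethoxyphosphoryloxy)-5-methoxy-5-oxopent-3-enyl]-1-methylcyclobutane-1,3-dicarboxylate
Conditions: NaH, Et2O, 0 °C; ClP(O)(OEt)2, 0 °C → rt
Reagents that add atoms: diethyl chlorophosphate, CCOP(=O)(Cl)OCC
Why: O-Phosphorylation of the sodium-chelated (Z)-enolate of the β-keto ester gives the (Z)-enol phosphate (phosphate and ester cis); NaH removes only the acidic β-dicarbonyl proton, so C3 is not touched.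

Step 8
Reactants: 14 dimethyl (1S,2R,3S,4S)-2-[4-(benzyloxy)-3-methoxyphenyl]-4-[(Z)-3-(diethoxyphosphoryloxy)-5-methoxy-5-oxopent-3-enyl]-1-methylcyclobutane-1,3-dicarboxylate
Product: 15 dimethyl (1S,2R,3S,4S)-2-[4-(benzyloxy)-3-methoxyphenyl]-4-[(E)-5-methoxy-3-methyl-5-oxopent-3-enyl]-1-methylcyclobutane-1,3-dicarboxylate
Conditions: Me2CuLi (from CuI and MeLi), Et2O, −78 → −45 °C
Reagents that add atoms: lithium dimethylcuprate, [Li+].C[Cu-]C (made from methyllithium, [Li]C, and CuI)
Why: Conjugate addition–elimination of the cuprate on the β-phosphoryloxy enoate replaces phosphate by methyl with retention of geometry, so the (Z)-enol phosphate gives the (E)-3-methyl enoate; saturated esters and aryl ethers do not react with the cuprate at this temperature.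

Step 9
Reactants: 15 dimethyl (1S,2R,3S,4S)-2-[4-(benzyloxy)-3-methoxyphenyl]-4-[(E)-5-methoxy-3-methyl-5-oxopent-3-enyl]-1-methylcyclobutane-1,3-dicarboxylate
Product: 16 (1S,2R,3S,4S)-2-[4-(benzyloxy)-3-methoxyphenyl]-4-[(E)-4-carboxy-3-methylbut-3-enyl]-1-methylcyclobutane-1,3-dicarboxylic acid
Conditions: LiOH·H2O, THF/MeOH/H2O, rt → 60 °C; 1 M HCl to pH 3
Reagents that add atoms: lithium hydroxide, [Li+].[OH-]
Why: Ester saponification: the enoate and the C3 ester should hydrolyse at room temperature and are then carboxylates, protected against epimerisation and isomerisation, before heat is applied for the neopentyl-type C1 ester.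

Step 10
Reactants: 17 (R)-3-bromo-2-methylpropan-1-ol; 18 (E)-but-2-en-1-amine hydrochloride
Product: 19 (S)-3-[(E)-but-2-en-1-ylamino]-2-methylpropan-1-ol
Conditions: 18 (3 equiv), K2CO3, MeCN, 70 °C
Reagents that add atoms: none
Why: SN2 N-alkylation of a primary amine by a primary bromide; the excess of amine suppresses dialkylation and the stereocentre is a bystander (the descriptor changes only by priority).

Step 11
Reactants: 19 (S)-3-[(E)-but-2-en-1-ylamino]-2-methylpropan-1-ol
Product: 20 methyl [(E)-but-2-en-1-yl][(S)-3-hydroxy-2-methylpropyl]carbamate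
Conditions: ClCO2Me, NaHCO3, CH2Cl2/H2O, 0 °C
Reagents that add atoms: methyl chloroformate, COC(=O)Cl
Why: Schotten–Baumann acylation: the secondary amine is far more nucleophilic than the primary alcohol, so only the nitrogen is acylated.

Step 12
Reactants: 20 methyl [(E)-but-2-en-1-yl][(S)-3-hydroxy-2-methylpropyl]carbamate
Product: 21 methyl [(E)-but-2-en-1-yl][(S)-2-methyl-3-oxopropyl]carbamate
Conditions: Dess–Martin periodinane, NaHCO3, CH2Cl2, 0 °C → rt
Reagents that add atoms: none
Why: Dess–Martin oxidation of a primary alcohol under buffered, non-basic conditions, which should preserve the α-methyl stereocentre; the aldehyde is used without chromatography.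

Step 13
Reactants: 21 methyl [(E)-but-2-en-1-yl][(S)-2-methyl-3-oxopropyl]carbamate
Product: 22 methyl [(E)-but-2-en-1-yl][(R)-2-methylbut-3-yn-1-yl]carbamate
Conditions: dimethyl (1-diazo-2-oxopropyl)phosphonate, K2CO3, MeOH, 0 °C → rt
Reagents that add atoms: dimethyl (1-diazo-2-oxopropyl)phosphonate, CC(=O)C(=[N+]=[N-])P(=O)(OC)OC
Why: Seyferth–Gilbert homologation with the Ohira–Bestmann reagent converts the aldehyde into the terminal alkyne under mild carbonate conditions at low temperature, chosen to keep the α-centre intact.

Step 14
Reactants: 22 methyl [(E)-but-2-en-1-yl][(R)-2-methylbut-3-yn-1-yl]carbamate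
Product: 24 methyl (4R,7S,7aS)-4,7-dimethyl-6-oxo-1,3,4,6,7,7a-hexahydro-2H-cyclopenta[c]pyridine-2-carboxylate, via hexacarbonyldicobalt alkyne complex 23 (not isolated)
Conditions: Co2(CO)8, CH2Cl2, rt; then N-methylmorpholine N-oxide, 0 °C → rt
Reagents that add atoms: octacarbonyldicobalt, O=C=[Co](=C=O)(=C=O)(=C=O)[Co](=C=O)(=C=O)(=C=O)=C=O
Why: Pauson–Khand [2+2+1] reaction: N-oxide removal of a CO ligand from 23 lets the tethered alkene insert, then CO insertion and reductive elimination close piperidine and cyclopentenone together. Syn addition to the (E)-alkene puts the C7 methyl trans to C1, and C7a is set relative to C4 by the pseudo-equatorial methyl group of the chair-like tether; C7 is also the thermodynamically preferred, base-equilibratable epimer.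

Step 15
Reactants: 24 methyl (4R,7S,7aS)-4,7-dimethyl-6-oxo-1,3,4,6,7,7a-hexahydro-2H-cyclopenta[c]pyridine-2-carboxylate
Product: 25 methyl (4R,4aS,7S,7aR)-4,7-dimethyl-6-oxooctahydro-2H-cyclopenta[c]pyridine-2-carboxylate
Conditions: H2 (1 atm), Pd/C, EtOAc, rt
Reagents that add atoms: none
Why: Heterogeneous hydrogenation adds H2 syn to the enone face opposite the neighbouring C4 methyl group, which is the face of H7a, so the ring fusion becomes cis (C4a set by substrate control).

Step 16
Reactants: 25 methyl (4R,4aS,7S,7aR)-4,7-dimethyl-6-oxooctahydro-2H-cyclopenta[c]pyridine-2-carboxylate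
Product: 26 (4R,4aS,6S,7S,7aR)-2,4,7-trimethyloctahydro-1H-cyclopenta[c]pyridin-6-ol (6-epimer of the amino alcohol of the target; hydroxyl trans to the C7 methyl group)
Conditions: LiAlH4, THF, 0 °C → reflux; H2O/NaOH work-up
Reagents that add atoms: none
Why: Hydride reduction: LiAlH4 should attack the ketone from the convex face (that of the ring-fusion hydrogens; the concave face is covered by the piperidine ring), giving the hydroxyl trans to the C7 methyl group; at reflux the same reagent reduces the methyl carbamate to N-methyl.

Step 17
Reactants: 16 (1S,2R,3S,4S)-2-[4-(benzyloxy)-3-methoxyphenyl]-4-[(E)-4-carboxy-3-methylbut-3-enyl]-1-methylcyclobutane-1,3-dicarboxylic acid; 26 (4R,4aS,6S,7S,7aR)-2,4,7-trimethyloctahydro-1H-cyclopenta[c]pyridin-6-ol (three molecules, one for each carboxyl group)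
Product: 27 O-benzyl ether of the target: tris[(4R,4aS,6R,7S,7aR)-2,4,7-trimethyloctahydro-1H-cyclopenta[c]pyridin-6-yl] ester of 16
Conditions: 26 (3.6 equiv), PPh3 (4 equiv), DIAD (4 equiv), THF, 0 °C → rt
Reagents that add atoms: two further molecules of amino alcohol 26, O[C@H]1C[C@@H]2[C@@H](CN(C)C[C@@H]2C)[C@@H]1C.O[C@H]1C[C@@H]2[C@@H](CN(C)C[C@@H]2C)[C@@H]1C
Why: Threefold Mitsunobu esterification in one flask: one molecule of 26 is consumed per carboxyl group, each hydroxyl is activated as an alkoxyphosphonium ion and displaced by a carboxylate of 16 (SN2) with inversion at C6, which places the three ester oxygens on the convex face cis to the C7 methyl groups. The acid is the nucleophile, so the hindered C1 carboxyl needs no activation and C3 meets no base.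

Step 18
Reactants: 27 O-benzyl ether of the target
Product: 28 CNP0251577.3 (target)
Conditions: BCl3, pentamethylbenzene, CH2Cl2, −78 °C; MeOH, aq NaHCO3
Reagents that add atoms: none
Why: Lewis acid debenzylation with a cation scavenger: BCl3 ionises the aryl benzyl ether at low temperature and pentamethylbenzene traps the benzyl cation (Friedel–Crafts), which should spare the aryl methyl ether, the three esters and the enoate; excess BCl3 covers the three amines, which are freed by the methanolic work-up.

## Compound list

1 | 4-(benzyloxy)-3-methoxybenzaldehyde | COc1cc(C=O)ccc1OCc1ccccc1 | starting material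
2 | glycine methyl ester hydrochloride | COC(=O)CN.Cl | starting material
3 | methyl (E)-N-[4-(benzyloxy)-3-methoxybenzylidene]glycinate | COC(=O)C/N=C/c1ccc(OCc2ccccc2)c(OC)c1 | intermediate
4 | 3-methylfuran-2(5H)-one | CC1=CCOC1=O | starting material
5 | methyl (3aR,4R,6R,6aS)-6-[4-(benzyloxy)-3-methoxyphenyl]-6a-methyl-1-oxohexahydro-1H-furo[3,4-c]pyrrole-4-carboxylate | COc1cc([C@H]2N[C@@H](C(=O)OC)[C@H](CO3)[C@]2(C)C3=O)ccc1OCc1ccccc1 | intermediate
6 | 1,1-diazene (N-nitrene) of pyrrolidine 5 | COc1cc([C@H]2[N+](=[N-])[C@@H](C(=O)OC)[C@H](CO3)[C@]2(C)C3=O)ccc1OCc1ccccc1 | intermediate (not isolated)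
7 | methyl (1R,5S,6R,7R)-7-[4-(benzyloxy)-3-methoxyphenyl]-1-methyl-2-oxo-3-oxabicyclo[3.2.0]heptane-6-carboxylate | COc1cc([C@H]2[C@@H](C(=O)OC)[C@H](CO3)[C@]2(C)C3=O)ccc1OCc1ccccc1 | intermediate
8 | dipotassium (1R,2R,3R,4S)-2-[4-(benzyloxy)-3-methoxyphenyl]-4-(hydroxymethyl)-1-methylcyclobutane-1,3-dicarboxylate | COc1cc([C@H]2[C@@H](C(=O)[O-])[C@H](CO)[C@]2(C)C(=O)[O-])ccc1OCc1ccccc1.[K+].[K+] | intermediate (not isolated)
9 | dimethyl (1R,2R,3R,4S)-2-[4-(benzyloxy)-3-methoxyphenyl]-4-(hydroxymethyl)-1-methylcyclobutane-1,3-dicarboxylate | COc1cc([C@H]2[C@@H](C(=O)OC)[C@H](CO)[C@]2(C)C(=O)OC)ccc1OCc1ccccc1 | intermediate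
10 | dimethyl (1R,2R,3R,4S)-2-[4-(benzyloxy)-3-methoxyphenyl]-4-(iodomethyl)-1-methylcyclobutane-1,3-dicarboxylate | COc1cc([C@H]2[C@@H](C(=O)OC)[C@H](CI)[C@]2(C)C(=O)OC)ccc1OCc1ccccc1 | intermediate
11 | methyl acetoacetate | CC(=O)CC(=O)OC | starting material
12 | sodium lithium dianion of methyl acetoacetate | C=C([O-])C=C([O-])OC.[Na+].[Li+] | intermediate (not isolated)
13 | dimethyl (1S,2R,3S,4S)-2-[4-(benzyloxy)-3-methoxyphenyl]-4-(5-methoxy-3,5-dioxopentyl)-1-methylcyclobutane-1,3-dicarboxylate | COc1cc([C@H]2[C@@H](C(=O)OC)[C@H](CCC(=O)CC(=O)OC)[C@]2(C)C(=O)OC)ccc1OCc1ccccc1 | intermediate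
14 | dimethyl (1S,2R,3S,4S)-2-[4-(benzyloxy)-3-methoxyphenyl]-4-[(Z)-3-(diethoxyphosphoryloxy)-5-methoxy-5-oxopent-3-enyl]-1-methylcyclobutane-1,3-dicarboxylate | COc1cc([C@H]2[C@@H](C(=O)OC)[C@H](CC/C(OP(=O)(OCC)OCC)=C/C(=O)OC)[C@]2(C)C(=O)OC)ccc1OCc1ccccc1 | intermediate
15 | dimethyl (1S,2R,3S,4S)-2-[4-(benzyloxy)-3-methoxyphenyl]-4-[(E)-5-methoxy-3-methyl-5-oxopent-3-enyl]-1-methylcyclobutane-1,3-dicarboxylate | COc1cc([C@H]2[C@@H](C(=O)OC)[C@H](CC/C(C)=C/C(=O)OC)[C@]2(C)C(=O)OC)ccc1OCc1ccccc1 | intermediate
16 | (1S,2R,3S,4S)-2-[4-(benzyloxy)-3-methoxyphenyl]-4-[(E)-4-carboxy-3-methylbut-3-enyl]-1-methylcyclobutane-1,3-dicarboxylic acid | COc1cc([C@H]2[C@@H](C(=O)O)[C@H](CC/C(C)=C/C(=O)O)[C@]2(C)C(=O)O)ccc1OCc1ccccc1 | intermediate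
17 | (R)-3-bromo-2-methylpropan-1-ol | OC[C@@H](C)CBr | starting material
18 | (E)-but-2-en-1-amine hydrochloride | C/C=C/CN.Cl | starting material
19 | (S)-3-[(E)-but-2-en-1-ylamino]-2-methylpropan-1-ol | OC[C@@H](C)CNC/C=C/C | intermediate
20 | methyl [(E)-but-2-en-1-yl][(S)-3-hydroxy-2-methylpropyl]carbamate | OC[C@@H](C)CN(C(=O)OC)C/C=C/C | intermediate
21 | methyl [(E)-but-2-en-1-yl][(S)-2-methyl-3-oxopropyl]carbamate | O=C[C@@H](C)CN(C(=O)OC)C/C=C/C | intermediate
22 | methyl [(E)-but-2-en-1-yl][(R)-2-methylbut-3-yn-1-yl]carbamate | C#C[C@@H](C)CN(C(=O)OC)C/C=C/C | intermediate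
23 | μ-alkyne hexacarbonyldicobalt complex of 22 | [CH]12[Co]3(=C=O)(=C=O)(=C=O)[Co]1(=C=O)(=C=O)(=C=O)C23[C@@H](C)CN(C(=O)OC)C/C=C/C | intermediate (not isolated)
24 | methyl (4R,7S,7aS)-4,7-dimethyl-6-oxo-1,3,4,6,7,7a-hexahydro-2H-cyclopenta[c]pyridine-2-carboxylate | O=C1C=C2[C@@H](CN(C(=O)OC)C[C@@H]2C)[C@@H]1C | intermediate
25 | methyl (4R,4aS,7S,7aR)-4,7-dimethyl-6-oxooctahydro-2H-cyclopenta[c]pyridine-2-carboxylate | O=C1C[C@@H]2[C@@H](CN(C(=O)OC)C[C@@H]2C)[C@@H]1C | intermediate
26 | (4R,4aS,6S,7S,7aR)-2,4,7-trimethyloctahydro-1H-cyclopenta[c]pyridin-6-ol | O[C@H]1C[C@@H]2[C@@H](CN(C)C[C@@H]2C)[C@@H]1C | intermediate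
27 | O-benzyl ether of the target (triester of 16 with three units of the C6-inverted amino alcohol) | COc1cc([C@H]2[C@@H](C(=O)O[C@@H]3C[C@@H]4[C@@H](CN(C)C[C@@H]4C)[C@@H]3C)[C@H](CC/C(C)=C/C(=O)O[C@@H]3C[C@@H]4[C@@H](CN(C)C[C@@H]4C)[C@@H]3C)[C@]2(C)C(=O)O[C@@H]2C[C@@H]3[C@@H](CN(C)C[C@@H]3C)[C@@H]2C)ccc1OCc1ccccc1 | intermediate
28 | CNP0251577.3 | COc1cc([C@H]2[C@@H](C(=O)O[C@@H]3C[C@@H]4[C@@H](CN(C)C[C@@H]4C)[C@@H]3C)[C@H](CC/C(C)=C/C(=O)O[C@@H]3C[C@@H]4[C@@H](CN(C)C[C@@H]4C)[C@@H]3C)[C@]2(C)C(=O)O[C@@H]2C[C@@H]3[C@@H](CN(C)C[C@@H]3C)[C@@H]2C)ccc1O | target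

## Step count and risks

Total: 18 steps. Longest linear sequence: 11 steps (steps 1–9, 17, 18, from aldehyde 1). The amino alcohol arm is 7 steps (steps 10–16) and joins at step 17.

**Step 3 (key step).**
- Risk: oxidative attack of the trivalent iodine reagent on the dialkoxyarene, or dehydrogenation of the benzylic amine, may compete with N-amination. The biradical may fragment by β-scission of the C1–C4 bond, or lose its geometry by rotation before it closes.
- Fallback: a stepwise hydrazine route that avoids hypervalent iodine. It sets out from 5 and returns at 7. Nitrosation with tert-butyl nitrite gives the N-nitrosopyrrolidine F1. Reduction with zinc in acetic acid gives the N-aminopyrrolidine F2. Oxidation of F2 with HgO generates the same diazene 6, which loses N2 to give 7.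

**Step 2.**
- Risk: sluggish addition to the trisubstituted, α-methylated dipolarophile (Michael addition without ring closure, imine hydrolysis) and erosion of exo or enantioselectivity.
- Fallback: a racemic, exo-directed cycloaddition followed by resolution. It sets out from 3 and 4 and returns at 5. Cu(CH3CN)4PF6 with racemic BINAP is used at room temperature, the exo adduct is separated, and the racemate is resolved by preparative chromatography on a chiral stationary phase. This delivers 5 and its mirror image F3, which is discarded.

**Step 4 (with step 5).**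
- Risk: relactonisation of the γ-hydroxy ester during methylation or iodination, which returns material to a lactone.
- Fallback: an irreversible lactone opening. It sets out from 7 and returns at 10. Sodium phenylselenide (PhSeSePh, NaBH4, DMF, 110 °C) opens the lactone by SN2 attack at the CH2–O carbon and also dealkylates the C3 ester, giving the seleno diacid F4. MeI/K2CO3 re-forms both methyl esters to give the selenide diester F5. MeI/NaI in DMF at 80 °C then exchanges the phenylseleno group for iodide (Se-methylation followed by displacement at carbon by iodide), giving 10.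

**Step 6.**
- Risk: the strongly basic dianion may deprotonate C3 (epimerisation) or add to a ring ester, and the β-branched iodide may react slowly or cyclise back to a lactone.
- Fallback: olefination instead of alkylation. It sets out from 9 and returns at 13. Dess–Martin oxidation gives the aldehyde F6. Horner–Wadsworth–Emmons reaction with the dianion of methyl 4-(diethoxyphosphoryl)-3-oxobutanoate (NaH, THF, 0 °C) gives the (E)-enone keto ester F7. Conjugate reduction with [(Ph3P)CuH]6 gives 13.

**Step 14.**
- Risk: slow alkene insertion for a 1,2-disubstituted alkene in a 1,7-enyne, and incomplete control of C7a by the remote C4 methyl group.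
- Fallback: a terminal alkene with later methylation. It sets out from 17 and returns at 24. Allylamine replaces 18 and the sequence of steps 10–13 gives (S)-3-(allylamino)-2-methylpropan-1-ol F8, its methyl carbamate F9, the aldehyde F10 and the N-allyl enyne F11. The Pauson–Khand reaction of the terminal alkene gives the 7-demethyl enone F12. Kinetic α'-deprotonation (LDA, THF, −78 °C) and MeI then introduce the C7 methyl group anti to the neighbouring C1 substituent, giving 24.

**Step 17.**
- Risk: incomplete esterification of the hindered C1 carboxylate and elimination from the activated alcohol, leaving mixtures of di- and triesters.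
- Fallback: carboxylate alkylation with a preformed sulfonate. It sets out from 26 and 16 and returns at 27. MsCl/Et3N converts 26 into the methanesulfonate F13. Cs2CO3 in DMF converts 16 into the tricesium tricarboxylate F14, which displaces three molecules of F13 at 50 °C with inversion to give 27.

## Further compounds

F1 | step 3 | methyl (3aR,4R,6R,6aS)-6-[4-(benzyloxy)-3-methoxyphenyl]-6a-methyl-5-nitroso-1-oxohexahydro-1H-furo[3,4-c]pyrrole-4-carboxylate | COc1cc([C@H]2N(N=O)[C@@H](C(=O)OC)[C@H](CO3)[C@]2(C)C3=O)ccc1OCc1ccccc1
F2 | step 3 | methyl (3aR,4R,6R,6aS)-5-amino-6-[4-(benzyloxy)-3-methoxyphenyl]-6a-methyl-1-oxohexahydro-1H-furo[3,4-c]pyrrole-4-carboxylate | COc1cc([C@H]2N(N)[C@@H](C(=O)OC)[C@H](CO3)[C@]2(C)C3=O)ccc1OCc1ccccc1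
F3 | step 2 | methyl (3aS,4S,6S,6aR)-6-[4-(benzyloxy)-3-methoxyphenyl]-6a-methyl-1-oxohexahydro-1H-furo[3,4-c]pyrrole-4-carboxylate (mirror image of 5) | COc1cc([C@@H]2N[C@H](C(=O)OC)[C@@H](CO3)[C@@]2(C)C3=O)ccc1OCc1ccccc1
F4 | step 4 | (1R,2R,3R,4S)-2-[4-(benzyloxy)-3-methoxyphenyl]-1-methyl-4-[(phenylselanyl)methyl]cyclobutane-1,3-dicarboxylic acid | COc1cc([C@H]2[C@@H](C(=O)O)[C@H](C[Se]c3ccccc3)[C@]2(C)C(=O)O)ccc1OCc1ccccc1
F5 | step 4 | dimethyl (1R,2R,3R,4S)-2-[4-(benzyloxy)-3-methoxyphenyl]-1-methyl-4-[(phenylselanyl)methyl]cyclobutane-1,3-dicarboxylate | COc1cc([C@H]2[C@@H](C(=O)OC)[C@H](C[Se]c3ccccc3)[C@]2(C)C(=O)OC)ccc1OCc1ccccc1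
F6 | step 6 | dimethyl (1R,2R,3R,4S)-2-[4-(benzyloxy)-3-methoxyphenyl]-4-formyl-1-methylcyclobutane-1,3-dicarboxylate | COc1cc([C@H]2[C@@H](C(=O)OC)[C@H](C=O)[C@]2(C)C(=O)OC)ccc1OCc1ccccc1
F7 | step 6 | dimethyl (1S,2R,3S,4S)-2-[4-(benzyloxy)-3-methoxyphenyl]-4-[(E)-5-methoxy-3,5-dioxopent-1-enyl]-1-methylcyclobutane-1,3-dicarboxylate | COc1cc([C@H]2[C@@H](C(=O)OC)[C@H](/C=C/C(=O)CC(=O)OC)[C@]2(C)C(=O)OC)ccc1OCc1ccccc1
F8 | step 14 | (S)-3-(allylamino)-2-methylpropan-1-ol | OC[C@@H](C)CNCC=C
F9 | step 14 | methyl allyl[(S)-3-hydroxy-2-methylpropyl]carbamate | OC[C@@H](C)CN(C(=O)OC)CC=C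
F10 | step 14 | methyl allyl[(S)-2-methyl-3-oxopropyl]carbamate | O=C[C@@H](C)CN(C(=O)OC)CC=C
F11 | step 14 | methyl allyl[(R)-2-methylbut-3-yn-1-yl]carbamate | C#C[C@@H](C)CN(C(=O)OC)CC=C
F12 | step 14 | methyl (4R,7aS)-4-methyl-6-oxo-1,3,4,6,7,7a-hexahydro-2H-cyclopenta[c]pyridine-2-carboxylate | O=C1C=C2[C@@H](CN(C(=O)OC)C[C@@H]2C)C1
F13 | step 17 | (4R,4aS,6S,7S,7aR)-2,4,7-trimethyloctahydro-1H-cyclopenta[c]pyridin-6-yl methanesulfonate | CS(=O)(=O)O[C@H]1C[C@@H]2[C@@H](CN(C)C[C@@H]2C)[C@@H]1C
F14 | step 17 | tricesium (1S,2R,3S,4S)-2-[4-(benzyloxy)-3-methoxyphenyl]-4-[(E)-4-carboxylato-3-methylbut-3-enyl]-1-methylcyclobutane-1,3-dicarboxylate | COc1cc([C@H]2[C@@H](C(=O)[O-])[C@H](CC/C(C)=C/C(=O)[O-])[C@]2(C)C(=O)[O-])ccc1OCc1ccccc1.[Cs+].[Cs+].[Cs+]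
A1 | alternative 1 | (4R,4aS,7S,7aR)-2,4,7-trimethyloctahydro-6H-cyclopenta[c]pyridin-6-one | O=C1C[C@@H]2[C@@H](CN(C)C[C@@H]2C)[C@@H]1C
A2 | alternative 1 | 2-methyl-4-[1-(methylamino)propan-2-yl]cyclopent-2-en-1-ol (hydroxyl trans to the side chain) | CNC[C@H](C)[C@@H]1C[C@@H](O)C(C)=C1
A3 | alternative 1 | N-methyl-N-methyleneiminium ion derived from A2 | C=[N+](C)C[C@H](C)[C@@H]1C[C@@H](O)C(C)=C1
A4 | alternative 1 | formaldehyde | C=O
A5 | alternative 2 | methyl (4R,7S,7aS)-4,7-dimethyl-6-oxo-1,3,4,6,7,7a-hexahydro-2H-cyclopenta[c]pyridine-2-carboxylate (identical with 24) | O=C1C=C2[C@@H](CN(C(=O)OC)C[C@@H]2C)[C@@H]1C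
A6 | alternative 2 | methyl [(E)-but-2-en-1-yl][(R)-2-methylbut-3-yn-1-yl]carbamate (identical with 22) | C#C[C@@H](C)CN(C(=O)OC)C/C=C/C
A7 | alternative 3 | 2-[4-(benzyloxy)-3-methoxyphenyl]-3-[(tert-butyldimethylsilyloxy)methyl]-1-methyl-4-vinylcyclobutane-1-carboxylic acid (vinyl and carboxyl cis) | COc1cc([C@H]2[C@@H](CO[Si](C)(C)C(C)(C)C)[C@H](C=C)[C@]2(C)C(=O)O)ccc1OCc1ccccc1
A8 | alternative 3 | eight-membered (Z)-allylic lactone with 4-aryl, 5-(silyloxymethyl) and 3-methyl groups (C3 epimer immaterial) | COc1cc([C@H]2[C@@H](CO[Si](C)(C)C(C)(C)C)/C=C\COC(=O)C2C)ccc1OCc1ccccc1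
A9 | alternative 3 | trimethylsilyl ketene acetal of A8 | COc1cc([C@H]2[C@@H](CO[Si](C)(C)C(C)(C)C)/C=C\COC(O[Si](C)(C)C)=C2C)ccc1OCc1ccccc1
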